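## Retrosynthetic overview

1. (Germacrane numbering: ring C1–C10, lactone arm C11–C13, C14 on C10, C15 on C4.) The target comes from its 15‑O‑silyl ether; the ten‑membered ring is closed last by ring‑closing metathesis at C4=C5 (ring‑cis).
2. The seco‑diene comes from a Nozaki–Hiyama–Kishi coupling (C1–C10, sets C1) of a (Z)‑alkenyl iodide with 4‑(silyloxymethyl)pent‑4‑enal.
3. The C8 ester is installed by Mitsunobu acylation with inversion, using (S)‑2‑methylbutanoic acid.
4. Key bond C7–C8: the β‑carbon of a 3‑(bromomethyl)butenolide is turned into a lactone‑homoenolate‑type allylzinc and added to (Z)‑3‑iodobut‑2‑enal; C6 relays to C7 and C8, and the exo‑methylene forms in the same step.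
5. Ring order: butenolide (metathesis of a 2‑(bromomethyl)acrylate of a resolved dienol), then α‑methylene‑γ‑lactone (Barbier), then the carbocycle (metathesis).

Assumption: in step 10 the antipode of the valinol‑derived oxazoline–sulfonamide ligand that gives the 1S carbinol is found by a two‑vial test with both antipodes; the route is written for that antipode (L*).

## Route

Step 1
Reactants: 1 rac‑(E)‑hexa‑1,4‑dien‑3‑ol
Product: 2 (3S,4E)‑hexa‑1,4‑dien‑3‑ol
Conditions: Ti(OiPr)4 (0.15 equiv), D‑(−)‑diisopropyl tartrate (0.2 equiv), t‑BuOOH (0.6 equiv), 4 Å MS, CH2Cl2, −20 °C, stop at about 60% conversion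
Reagents that add atoms: none
Why: Sharpless kinetic resolution: with D‑(−)‑tartrate the (R)‑alcohol is epoxidised fast at its (E)‑propenyl olefin, while the (S)‑alcohol (mismatched there, and only slowly epoxidised at its vinyl group) is recovered in high ee, which fixes the future C6.

Step 2
Reactants: 2 (3S,4E)‑hexa‑1,4‑dien‑3‑ol; 3 2‑(bromomethyl)prop‑2‑enoic acid
Product: 4 (3S,4E)‑hexa‑1,4‑dien‑3‑yl 2‑(bromomethyl)prop‑2‑enoate
Conditions: DCC, DMAP (5 mol %), CH2Cl2, 0 °C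
Reagents that add atoms: none
Why: Steglich esterification at 0 °C with little DMAP acylates the bis‑allylic alcohol without displacing the allylic bromide or touching the stereocentre.

Step 3
Reactants: 4 (3S,4E)‑hexa‑1,4‑dien‑3‑yl 2‑(bromomethyl)prop‑2‑enoate
Product: 5 (5R)‑3‑(bromomethyl)‑5‑[(1E)‑prop‑1‑en‑1‑yl]furan‑2(5H)‑one
Conditions: second‑generation Grubbs catalyst RuCl2(=CHPh)(PCy3)(H2IMes) (5 mol %), CH2Cl2 (0.01 M), 40 °C
Reagents that add atoms: none
Why: Ring‑closing metathesis: the ruthenium alkylidene loads on the terminal vinyl group and closes onto the acrylate, the slower propenyl group is kept as the later C5 terminus, and the stereocentre is untouched (3S in 4 is 5R in 5 by priority change only).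

Step 4
Reactants: 6 but‑2‑yn‑1‑ol
Product: 8 (2Z)‑3‑iodobut‑2‑en‑1‑ol, via cyclic alkenylalanate 7 (not isolated)
Conditions: NaAlH2(OCH2CH2OMe)2, THF, 0 °C to rt; then I2, −78 to 0 °C
Reagents that add atoms: iodine, II; sodium bis(2‑methoxyethoxy)aluminium dihydride, [Na+].[AlH2-](OCCOC)OCCOC (its aluminium, sodium and alkoxide atoms stay only in 7)
Why: Hydroxyl‑directed trans‑hydroalumination puts hydride on C2 and aluminium on C3 in a five‑membered alanate, and iodinolysis with retention gives only the (Z)‑iodoalkene, which fixes the ring‑cis C9=C10 geometry.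

Step 5
Reactants: 8 (2Z)‑3‑iodobut‑2‑en‑1‑ol
Product: 9 (2Z)‑3‑iodobut‑2‑enal
Conditions: MnO2, CH2Cl2, rt, dark
Reagents that add atoms: none
Why: Neutral MnO2 oxidation of the allylic alcohol gives the enal without Z/E isomerisation.

Step 6
Reactants: 5 (5R)‑3‑(bromomethyl)‑5‑[(1E)‑prop‑1‑en‑1‑yl]furan‑2(5H)‑one; 9 (2Z)‑3‑iodobut‑2‑enal
Product: 11 (4R,5R)‑4‑[(1R,2Z)‑1‑hydroxy‑3‑iodobut‑2‑en‑1‑yl]‑3‑methylidene‑5‑[(1E)‑prop‑1‑en‑1‑yl]oxolan‑2‑one, via allylzinc bromide 10 (not isolated)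
Conditions: Zn dust (3 equiv), THF / sat. aq. NH4Cl, 0 °C
Reagents that add atoms: zinc, [Zn] (stays only in 10)
Why: Barbier (Dreiding–Schmidt‑type) allylation: zinc insertion makes the normally electrophilic butenolide β‑carbon C7 a homoenolate‑type nucleophile that attacks the aldehyde carbon C8 with allylic transposition to the exo‑methylene; attack is anti to the C6 propenyl group (6,7‑trans) and goes through a chair transition state of the E‑locked allylzinc with the aldehyde residue equatorial (C7/C8 anti, 8R), while the alkenyl iodide is inert to zinc.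

Step 7
Reactants: 11 (4R,5R)‑4‑[(1R,2Z)‑1‑hydroxy‑3‑iodobut‑2‑en‑1‑yl]‑3‑methylidene‑5‑[(1E)‑prop‑1‑en‑1‑yl]oxolan‑2‑one; 12 (2S)‑2‑methylbutanoic acid
Product: 13 (1S,2Z)‑3‑iodo‑1‑{(2R,3S)‑4‑methylidene‑5‑oxo‑2‑[(1E)‑prop‑1‑en‑1‑yl]oxolan‑3‑yl}but‑2‑en‑1‑yl (2S)‑2‑methylbutanoate
Conditions: PPh3, DIAD (premixed), toluene, −20 to 0 °C
Reagents that add atoms: none
Why: Mitsunobu esterification: SN2 displacement of the alkoxyphosphonium by the carboxylate inverts C8 to the 8β‑acyloxy configuration of the target; the electron‑poor iodoalkene disfavours ionisation and SN2′, and the acid stereocentre is not touched.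

Step 8
Reactants: 14 2‑methylidenepropane‑1,3‑diol
Product: 15 2‑{[(tert‑butyldimethylsilyl)oxy]methyl}prop‑2‑en‑1‑ol
Conditions: NaH (1.0 equiv), THF, 0 °C; then TBSCl (1.0 equiv)
Reagents that add atoms: tert‑butyldimethylsilyl chloride, CC(C)(C)[Si](C)(C)Cl
Why: Monosilylation of the symmetric diol through its sparingly soluble monosodium alkoxide (McDougal protocol).

Step 9
Reactants: 15 2‑{[(tert‑butyldimethylsilyl)oxy]methyl}prop‑2‑en‑1‑ol
Product: 17 4‑{[(tert‑butyldimethylsilyl)oxy]methyl}pent‑4‑enal, via allyl vinyl ether 16 (not isolated)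
Conditions: Pd(OAc)2 (2 mol %), 1,10‑phenanthroline (2 mol %), butyl vinyl ether (10 equiv), 75 °C; then 140 °C, sealed tube
Reagents that add atoms: butyl vinyl ether, C=COCCCC
Why: Palladium‑catalysed vinyl ether exchange followed by Claisen [3,3] rearrangement gives the γ,δ‑unsaturated aldehyde that carries C1–C4, C15 and the 1,1‑disubstituted olefin.

Step 10
Reactants: 13 (1S,2Z)‑3‑iodo‑1‑{(2R,3S)‑4‑methylidene‑5‑oxo‑2‑[(1E)‑prop‑1‑en‑1‑yl]oxolan‑3‑yl}but‑2‑en‑1‑yl (2S)‑2‑methylbutanoate; 17 4‑{[(tert‑butyldimethylsilyl)oxy]methyl}pent‑4‑enal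
Product: 19 (1R,2Z,4S)‑7‑{[(tert‑butyldimethylsilyl)oxy]methyl}‑4‑hydroxy‑3‑methyl‑1‑{(2R,3S)‑4‑methylidene‑5‑oxo‑2‑[(1E)‑prop‑1‑en‑1‑yl]oxolan‑3‑yl}octa‑2,7‑dien‑1‑yl (2S)‑2‑methylbutanoate, via alkenylchromium dichloride 18 (not isolated)
Conditions: CrCl2 (4 equiv), L* = N‑[2‑(4‑isopropyl‑4,5‑dihydrooxazol‑2‑yl)‑6‑methylphenyl]methanesulfonamide (4.4 equiv), Et3N (4.4 equiv), NiCl2 (0.1 equiv), THF, rt
Reagents that add atoms: chromium dichloride, [Cr+2].[Cl-].[Cl-] (chromium and chloride stay only in 18)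
Why: Nozaki–Hiyama–Kishi coupling: nickel‑catalysed activation and transmetalation make the C10–I carbon a nucleophilic alkenylchromium (trivalent chromium) with retention of the Z geometry, and the chiral sulfonamide on chromium selects the aldehyde face to give the 1S carbinol by reagent control; lactone, ester and silyl ether are tolerated (C8 is now labelled R only because iodine is replaced by carbon).

Step 11
Reactants: 19 (1R,2Z,4S)‑7‑{[(tert‑butyldimethylsilyl)oxy]methyl}‑4‑hydroxy‑3‑methyl‑1‑{(2R,3S)‑4‑methylidene‑5‑oxo‑2‑[(1E)‑prop‑1‑en‑1‑yl]oxolan‑3‑yl}octa‑2,7‑dien‑1‑yl (2S)‑2‑methylbutanoate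
Product: 20 15‑O‑tert‑butyldimethylsilyl ether of the target
Conditions: second‑generation Hoveyda–Grubbs catalyst RuCl2(=CH‑C6H4‑2‑OiPr)(H2IMes) (15 mol %), 1,4‑benzoquinone (30 mol %), toluene (1 mM), 80 °C, slow addition
Reagents that add atoms: none
Why: Ring‑closing metathesis with loss of propene: the ten‑membered ring enforces the ring‑cis trisubstituted C4=C5 olefin (C3 cis to C6), closure onto C9=C10 would give a strained trans‑fused bicyclo[3.3.0] system, and the α‑methylene lactone is a poor metathesis partner.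

Step 12
Reactants: 20 15‑O‑tert‑butyldimethylsilyl ether of the target
Product: 21 CNP0526758.1
Conditions: HF·pyridine, pyridine / THF, 0 °C to rt
Reagents that add atoms: none
Why: Buffered fluoride desilylation of the primary allylic silyl ether leaves the α‑methylene lactone, the ester, the free C1 carbinol and both olefin geometries untouched.

## Compound list

1 | rac‑(E)‑hexa‑1,4‑dien‑3‑ol | C=CC(O)/C=C/C | starting material
2 | (3S,4E)‑hexa‑1,4‑dien‑3‑ol | C=C[C@H](O)/C=C/C | intermediate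
3 | 2‑(bromomethyl)prop‑2‑enoic acid | C=C(CBr)C(=O)O | starting material
4 | (3S,4E)‑hexa‑1,4‑dien‑3‑yl 2‑(bromomethyl)prop‑2‑enoate | C=C[C@H](OC(=O)C(=C)CBr)/C=C/C | intermediate
5 | (5R)‑3‑(bromomethyl)‑5‑[(1E)‑prop‑1‑en‑1‑yl]furan‑2(5H)‑one | BrCC1=C[C@@H](/C=C/C)OC1=O | intermediate
6 | but‑2‑yn‑1‑ol | CC#CCO | starting material
7 | sodium 2,2‑bis(2‑methoxyethoxy)‑3‑methyl‑2,5‑dihydro‑1,2‑oxaaluminol‑2‑uide (cyclic alkenylalanate) | CC1=CCO[Al-]1(OCCOC)OCCOC.[Na+] | intermediate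
8 | (2Z)‑3‑iodobut‑2‑en‑1‑ol | C/C(I)=C/CO | intermediate
9 | (2Z)‑3‑iodobut‑2‑enal | C/C(I)=C/C=O | intermediate
10 | bromo{[(5R)‑2‑oxo‑5‑[(1E)‑prop‑1‑en‑1‑yl]‑2,5‑dihydrofuran‑3‑yl]methyl}zinc (allylzinc bromide) | Br[Zn]CC1=C[C@@H](/C=C/C)OC1=O | intermediate
11 | (4R,5R)‑4‑[(1R,2Z)‑1‑hydroxy‑3‑iodobut‑2‑en‑1‑yl]‑3‑methylidene‑5‑[(1E)‑prop‑1‑en‑1‑yl]oxolan‑2‑one | C=C1C(=O)O[C@H](/C=C/C)[C@H]1[C@@H](O)/C=C(C)\I | intermediate
12 | (2S)‑2‑methylbutanoic acid | CC[C@H](C)C(=O)O | starting material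
13 | (1S,2Z)‑3‑iodo‑1‑{(2R,3S)‑4‑methylidene‑5‑oxo‑2‑[(1E)‑prop‑1‑en‑1‑yl]oxolan‑3‑yl}but‑2‑en‑1‑yl (2S)‑2‑methylbutanoate | C=C1C(=O)O[C@H](/C=C/C)[C@H]1[C@H](OC(=O)[C@@H](C)CC)/C=C(C)\I | intermediate
14 | 2‑methylidenepropane‑1,3‑diol | C=C(CO)CO | starting material
15 | 2‑{[(tert‑butyldimethylsilyl)oxy]methyl}prop‑2‑en‑1‑ol | C=C(CO)CO[Si](C)(C)C(C)(C)C | intermediate
16 | tert‑butyl({2‑[(ethenyloxy)methyl]prop‑2‑en‑1‑yl}oxy)dimethylsilane (allyl vinyl ether) | C=COCC(=C)CO[Si](C)(C)C(C)(C)C | intermediate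
17 | 4‑{[(tert‑butyldimethylsilyl)oxy]methyl}pent‑4‑enal | O=CCCC(=C)CO[Si](C)(C)C(C)(C)C | intermediate
18 | alkenylchromium dichloride from 13 (CrCl2 in place of iodine, trivalent chromium) | C=C1C(=O)O[C@H](/C=C/C)[C@H]1[C@H](OC(=O)[C@@H](C)CC)/C=C(C)\[Cr](Cl)Cl | intermediate
19 | (1R,2Z,4S)‑7‑{[(tert‑butyldimethylsilyl)oxy]methyl}‑4‑hydroxy‑3‑methyl‑1‑{(2R,3S)‑4‑methylidene‑5‑oxo‑2‑[(1E)‑prop‑1‑en‑1‑yl]oxolan‑3‑yl}octa‑2,7‑dien‑1‑yl (2S)‑2‑methylbutanoate | C=C1C(=O)O[C@H](/C=C/C)[C@H]1[C@H](OC(=O)[C@@H](C)CC)/C=C(C)\[C@@H](O)CCC(=C)CO[Si](C)(C)C(C)(C)C | intermediate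
20 | (1S,6R,7R,8R)‑15‑[(tert‑butyldimethylsilyl)oxy]‑1‑hydroxy‑8‑[(2S)‑2‑methylbutanoyloxy]germacra‑4,9,11(13)‑trien‑12,6‑olide, C4=C5 and C9=C10 ring‑cis | C=C1C(=O)O[C@@H]2/C=C(/CO[Si](C)(C)C(C)(C)C)CC[C@H](O)/C(C)=C\[C@@H](OC(=O)[C@@H](C)CC)[C@@H]12 | intermediate
21 | CNP0526758.1: (1S,6R,7R,8R)‑1,15‑dihydroxy‑8‑[(2S)‑2‑methylbutanoyloxy]germacra‑4,9,11(13)‑trien‑12,6‑olide, 4E,9Z (both ring‑cis) | C=C1C(=O)O[C@@H]2/C=C(/CO)CC[C@H](O)/C(C)=C\[C@@H](OC(=O)[C@@H](C)CC)[C@@H]12 | target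

Note on descriptors: the only change of geometry at a stereocentre after step 1 is the inversion at C8 in step 7. The other changes of CIP letters at C7 and C8 (11 to 13, 13 to 19, 19 to 20) come from priority changes alone.

## Count and risks

Total steps: 12. Longest linear sequence: 8 (steps 1, 2, 3, 6, 7, 10, 11, 12).

Step 7 (Mitsunobu at a hindered allylic carbinol next to C7; elimination toward C7 or partial retention are the dangers). Fallback, setting out from 5 and 9 and coming back at 13: make the 8β configuration directly by an open‑transition‑state allylation instead of inverting it. Pd(PPh3)4 (zerovalent palladium) with hexabutylditin converts 5 into (5R)‑5‑[(1E)‑prop‑1‑en‑1‑yl]‑3‑[(tributylstannyl)methyl]furan‑2(5H)‑one F1. BF3·OEt2 in CH2Cl2 at −78 °C adds the stannane to 9 through an antiperiplanar open transition state, still anti to the propenyl group, and gives the syn alcohol (4R,5R)‑4‑[(1S,2Z)‑1‑hydroxy‑3‑iodobut‑2‑en‑1‑yl]‑3‑methylidene‑5‑[(1E)‑prop‑1‑en‑1‑yl]oxolan‑2‑one F2. Acylation of this alcohol with 12 (DCC, DMAP) goes with retention and gives 13.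

Step 10 (facial control at C1 by the chiral chromium complex on a large substrate may be incomplete). Fallback, setting out from 13 and 17 and coming back at 19: run the coupling without ligand (CrCl2, NiCl2 cat., DMSO) to the C1‑epimeric mixture of 19 F3. Oxidise the allylic alcohol with MnO2 to the (Z)‑enone, the C1 ketone of 19 F4. Reduce it with (R)‑2‑methyl‑CBS‑oxazaborolidine and catecholborane in toluene at −78 °C; with the alkenyl group as the large substituent this gives the 1S alcohol 19.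

Step 11 (ten‑membered ring, trisubstituted olefin, slow initiation at the propenyl and 1,1‑disubstituted olefins). Fallback, setting out from 19 and coming back at 21: change the ring‑closing substrate and the order of events. HF·pyridine first gives the 1,15‑diol, 15‑desilyl 19 F5. The ring is then closed last on this unprotected diene with the same ruthenium catalyst; the free allylic hydroxyl next to the 1,1‑disubstituted olefin assists alkylidene transfer and the bulky silyl ether is gone, so the metathesis gives 21 directly.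

Further compounds
F1 | step 7 | (5R)‑5‑[(1E)‑prop‑1‑en‑1‑yl]‑3‑[(tributylstannyl)methyl]furan‑2(5H)‑one | CCCC[Sn](CCCC)(CCCC)CC1=C[C@@H](/C=C/C)OC1=O
F2 | step 7 | (4R,5R)‑4‑[(1S,2Z)‑1‑hydroxy‑3‑iodobut‑2‑en‑1‑yl]‑3‑methylidene‑5‑[(1E)‑prop‑1‑en‑1‑yl]oxolan‑2‑one | C=C1C(=O)O[C@H](/C=C/C)[C@H]1[C@H](O)/C=C(C)\I
F3 | step 10 | C1‑epimeric mixture of 19 | C=C1C(=O)O[C@H](/C=C/C)[C@H]1[C@H](OC(=O)[C@@H](C)CC)/C=C(C)\C(O)CCC(=C)CO[Si](C)(C)C(C)(C)C
F4 | step 10 | C1 ketone of 19 ((Z)‑enone) | C=C1C(=O)O[C@H](/C=C/C)[C@H]1[C@H](OC(=O)[C@@H](C)CC)/C=C(C)\C(=O)CCC(=C)CO[Si](C)(C)C(C)(C)C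
F5 | step 11 | 15‑desilyl 19 (1,15‑diol) | C=C1C(=O)O[C@H](/C=C/C)[C@H]1[C@H](OC(=O)[C@@H](C)CC)/C=C(C)\[C@@H](O)CCC(=C)CO
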